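**Plan**
- Retrosynthesis: the benzylic ester C–O bond is cut first, then ring B is dismantled at C1'–C6', C2'–C3' and C3'–C4', leading back to an ethynyl ether of ring A and 3-methylcyclobutenone.
- The enabling feature is ring B itself: ether oxygen at C1', OH at C3', CH3 at C5', hydrogen at C2', C4' and C6'. This is the resorcinol monoether with a meta methyl group that a terminal ynol ether (C1', C2') and 3-methylcyclobutenone (C3' to C6') assemble in a Danheiser benzannulation.
- Forward: ring A is bought as 2-hydroxy-5-methoxybenzaldehyde, oxygenated at C3, differentiated (O-benzyl, CH2OSi(iPr)3), and its crowded phenol oxygen is turned into an ethynyl ether with trichloroethylene and n-BuLi.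
- Ring B, the only ring that is made, is then grown on that oxygen by heating with 3-methylcyclobutenone (two steps from propyne), so no hindered diaryl ether coupling is needed.
- Hydrogenolysis, desilylation and lipase-catalysed acyl transfer from vinyl palmitate to the benzylic alcohol finish the route.
- The target has no stereocentre; the issues are regiochemical, settled by the directing phenol of ring A, the polarisation of the ynol ether and the methyl position of the cyclobutenone.

Key step: step 10

Remark: betaethrin H has no stereogenic element, so the route controls regiochemistry only; reagents without a number are ordinary commercial chemicals.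

**Route**

Step 1
Reactants: 1 2-hydroxy-5-methoxybenzaldehyde
Product: 2 3-bromo-2-hydroxy-5-methoxybenzaldehyde
Conditions: Br2 (1.05 equiv), NaOAc, AcOH, rt
Reagents that add atoms: bromine, BrBr
Why: Electrophilic aromatic bromination should go to C3, the only free position ortho to the phenol (its para position carries OCH3), because the hydroxyl outweighs the methoxy and formyl groups as director.

Step 2
Reactants: 2 3-bromo-2-hydroxy-5-methoxybenzaldehyde
Product: 3 2,3-dihydroxy-5-methoxybenzaldehyde
Conditions: NaOH (aq), Cu powder (cat.), reflux, N2; then HCl (aq)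
Reagents that add atoms: sodium hydroxide, [Na+].[OH-]
Why: Copper-mediated Ullmann-type hydroxylation of an ortho-bromophenoxide, the reaction type that converts 5-bromovanillin into 5-hydroxyvanillin; the phenoxide shields the aldehyde from Cannizzaro disproportionation.

Step 3
Reactants: 3 2,3-dihydroxy-5-methoxybenzaldehyde
Product: 5 3-(benzyloxy)-2-hydroxy-5-methoxybenzaldehyde, via disodium 3-formyl-5-methoxybenzene-1,2-diolate 4 (not isolated)
Conditions: NaH (2.2 equiv), DMSO/THF, rt; then BnBr (1.0 equiv), rt; HCl (aq)
Reagents that add atoms: benzyl bromide, BrCc1ccccc1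
Why: Regioselective Williamson etherification of the catechol dianion, in which the C2 phenoxide is conjugated with and chelated to the formyl group, so the more basic C3 phenoxide should take the single equivalent of benzyl bromide, as it does in 2,3-dihydroxybenzaldehyde itself.

Step 4
Reactants: 5 3-(benzyloxy)-2-hydroxy-5-methoxybenzaldehyde
Product: 6 2-(benzyloxy)-6-(hydroxymethyl)-4-methoxyphenol
Conditions: NaBH4, MeOH/THF, 0 °C
Reagents that add atoms: none
Why: Borohydride reduction of the aryl aldehyde to the benzylic alcohol, which leaves the benzyl ether and the phenol untouched.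

Step 5
Reactants: 6 2-(benzyloxy)-6-(hydroxymethyl)-4-methoxyphenol
Product: 7 2-(benzyloxy)-4-methoxy-6-{[(triisopropylsilyl)oxy]methyl}phenol
Conditions: iPr3SiCl (1.05 equiv), imidazole, CH2Cl2, 0 °C → rt
Reagents that add atoms: chlorotriisopropylsilane, CC(C)[Si](Cl)(C(C)C)C(C)C
Why: Chemoselective silylation (silyl ether formation) in which the primary benzylic hydroxyl should react with the bulky silyl chloride well before the hydrogen-bonded phenol flanked by two ortho substituents, as in the monosilylation of salicyl alcohols.

Step 6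
Reactants: 7 2-(benzyloxy)-4-methoxy-6-{[(triisopropylsilyl)oxy]methyl}phenol
Product: 8 1-(benzyloxy)-2-{[(E)-1,2-dichloroethenyl]oxy}-5-methoxy-3-{[(triisopropylsilyl)oxy]methyl}benzene
Conditions: Cl2C=CHCl (2 equiv), K2CO3, DMF, 70 °C
Reagents that add atoms: trichloroethylene, ClC=C(Cl)Cl
Why: Base turns trichloroethylene into dichloroacetylene, to which the phenoxide adds in anti fashion to give the (E)-1,2-dichlorovinyl ether (the standard O-dichlorovinylation of phenols); silyl and benzyl ethers tolerate K2CO3 in DMF.

Step 7
Reactants: 8 1-(benzyloxy)-2-{[(E)-1,2-dichloroethenyl]oxy}-5-methoxy-3-{[(triisopropylsilyl)oxy]methyl}benzene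
Product: 11 1-(benzyloxy)-2-(ethynyloxy)-5-methoxy-3-{[(triisopropylsilyl)oxy]methyl}benzene, via aryl chloroethynyl ether 9 (not isolated), via lithium aryloxyacetylide 10 (not isolated)
Conditions: n-BuLi (2.5 equiv), Et2O, −78 → −40 °C; then H2O, −78 → 0 °C; used at once
Reagents that add atoms: none
Why: Elimination–exchange route to ynol ethers, in which the first equivalent of n-BuLi dehydrochlorinates 8 to chloroalkyne 9, the second effects chlorine–lithium exchange to acetylide 10 and water protonates it, while the low temperature keeps the benzyl and silyl ethers out of reach of the base.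

Step 8
Reactants: 12 propyne
Product: 13 4,4-dichloro-3-methylcyclobut-2-en-1-one
Conditions: Cl3CCOCl, Zn(Cu) couple, Et2O/DME, 0 °C → rt
Reagents that add atoms: trichloroacetyl chloride, ClC(=O)C(Cl)(Cl)Cl
Why: Zinc dechlorinates the acid chloride to dichloroketene, which adds to the alkyne in a [2+2] cycloaddition with its carbonyl carbon bonding to the terminal CH, so the methyl group ends at C3.

Step 9
Reactants: 13 4,4-dichloro-3-methylcyclobut-2-en-1-one
Product: 14 3-methylcyclobut-2-en-1-one
Conditions: Zn dust, AcOH, TMEDA, EtOH, 0 °C → rt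
Reagents that add atoms: none
Why: Reductive dechlorination of an α,α-dichloroketone with zinc in buffered acetic acid, the usual finish of the dichloroketene route to 3-substituted cyclobutenones; the volatile product should be distilled and stored cold.

Step 10
Reactants: 11 1-(benzyloxy)-2-(ethynyloxy)-5-methoxy-3-{[(triisopropylsilyl)oxy]methyl}benzene; 14 3-methylcyclobut-2-en-1-one
Product: 19 3-[2-(benzyloxy)-4-methoxy-6-{[(triisopropylsilyl)oxy]methyl}phenoxy]-5-methylphenol, via vinylketene 15 (not isolated), via vinylcyclobutenone 16 (not isolated), via dienylketene 17 (not isolated), via cyclohexadienone 18 (not isolated)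
Conditions: 14 (2 equiv), toluene, 80 → 110 °C, sealed tube; then K2CO3 (cat.), MeOH, rt
Reagents that add atoms: none
Why: This is a Danheiser benzannulation, known for alkoxy- and silyloxyacetylenes and applied here to an aryloxyacetylene of the same ynol ether class: heat opens 14 by 4π electrocyclic ring opening to vinylketene 15, whose ketene C=C adds 11 in a [2+2] cycloaddition to give 4-vinylcyclobutenone 16, which opens again (4π) to dienylketene 17. Ring B, the only ring formed, closes by thermal disrotatory 6π electrocyclisation of 17 (ketene carbon to the terminal CH2), and dienone 18 tautomerises irreversibly to the phenol. The new bonds are C2'–C3' and C1'–C6' from the [2+2] step and C3'–C4' from the ring closure; no stereocentre results, the one in 16 being lost again. The selectivity needed is regiochemical: the nucleophilic CH terminus of the ynol ether attacks the electrophilic ketene carbonyl carbon, which places the aryloxy group meta to the new hydroxyl, and the methyl group arrives at C5' from C3 of 14. The 2,6-disubstituted ring A is twisted out of conjugation with the ether oxygen, which should keep its lone pair available to the alkyne, and an aryl ynol ether has no β-hydrogen for retro-ene fragmentation on heating; surplus 14 allows for ketene dimerisation, and the methanolysis returns any phenol acylated by the ketene.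

Step 11
Reactants: 19 3-[2-(benzyloxy)-4-methoxy-6-{[(triisopropylsilyl)oxy]methyl}phenoxy]-5-methylphenol
Product: 20 3-[2-hydroxy-4-methoxy-6-{[(triisopropylsilyl)oxy]methyl}phenoxy]-5-methylphenol
Conditions: H2 (1 atm), 10% Pd/C, EtOAc, rt
Reagents that add atoms: none
Why: Catalytic hydrogenolysis of the aryl benzyl ether, which in neutral ethyl acetate should spare the benzylic silyl ether and the diaryl ether; it is placed before the ester is introduced because a benzylic palmitate would not survive it.

Step 12
Reactants: 20 3-[2-hydroxy-4-methoxy-6-{[(triisopropylsilyl)oxy]methyl}phenoxy]-5-methylphenol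
Product: 21 3-[2-hydroxy-6-(hydroxymethyl)-4-methoxyphenoxy]-5-methylphenol
Conditions: Bu4NF, AcOH, THF, 0 °C → rt
Reagents that add atoms: none
Why: Fluoride-induced cleavage of the primary silyl ether, buffered with acetic acid so that the two phenols are not held as air-sensitive phenoxides.

Step 13
Reactants: 21 3-[2-hydroxy-6-(hydroxymethyl)-4-methoxyphenoxy]-5-methylphenol; 22 vinyl palmitate
Product: 23 betaethrin H, [3-hydroxy-2-(3-hydroxy-5-methylphenoxy)-5-methoxyphenyl]methyl hexadecanoate
Conditions: Novozym 435 (immobilised Candida antarctica lipase B), 22 (2 equiv), t-BuOMe/THF, 4 Å MS, 40 °C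
Reagents that add atoms: none
Why: Lipase-catalysed irreversible transesterification with a vinyl ester, in which the enzyme should acylate the primary benzylic alcohol and leave both phenols free, as with hydroxybenzyl alcohols and tyrosol; the vinyl alcohol released tautomerises to acetaldehyde.

**Compound list**

1 | 2-hydroxy-5-methoxybenzaldehyde | COc1ccc(O)c(C=O)c1 | starting material
2 | 3-bromo-2-hydroxy-5-methoxybenzaldehyde | COc1cc(Br)c(O)c(C=O)c1 | intermediate
3 | 2,3-dihydroxy-5-methoxybenzaldehyde | COc1cc(O)c(O)c(C=O)c1 | intermediate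
4 | disodium 3-formyl-5-methoxybenzene-1,2-diolate (not isolated) | [Na+].[Na+].COc1cc([O-])c([O-])c(C=O)c1 | intermediate
5 | 3-(benzyloxy)-2-hydroxy-5-methoxybenzaldehyde | COc1cc(OCc2ccccc2)c(O)c(C=O)c1 | intermediate
6 | 2-(benzyloxy)-6-(hydroxymethyl)-4-methoxyphenol | COc1cc(CO)c(O)c(OCc2ccccc2)c1 | intermediate
7 | 2-(benzyloxy)-4-methoxy-6-{[(triisopropylsilyl)oxy]methyl}phenol | COc1cc(CO[Si](C(C)C)(C(C)C)C(C)C)c(O)c(OCc2ccccc2)c1 | intermediate
8 | 1-(benzyloxy)-2-{[(E)-1,2-dichloroethenyl]oxy}-5-methoxy-3-{[(triisopropylsilyl)oxy]methyl}benzene | Cl/C=C(/Cl)Oc1c(CO[Si](C(C)C)(C(C)C)C(C)C)cc(OC)cc1OCc1ccccc1 | intermediate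
9 | 1-(benzyloxy)-2-[(chloroethynyl)oxy]-5-methoxy-3-{[(triisopropylsilyl)oxy]methyl}benzene (not isolated) | ClC#COc1c(CO[Si](C(C)C)(C(C)C)C(C)C)cc(OC)cc1OCc1ccccc1 | intermediate
10 | lithium 2-[2-(benzyloxy)-4-methoxy-6-{[(triisopropylsilyl)oxy]methyl}phenoxy]ethyn-1-ide (not isolated) | [Li]C#COc1c(CO[Si](C(C)C)(C(C)C)C(C)C)cc(OC)cc1OCc1ccccc1 | intermediate
11 | 1-(benzyloxy)-2-(ethynyloxy)-5-methoxy-3-{[(triisopropylsilyl)oxy]methyl}benzene | C#COc1c(CO[Si](C(C)C)(C(C)C)C(C)C)cc(OC)cc1OCc1ccccc1 | intermediate
12 | propyne | CC#C | starting material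
13 | 4,4-dichloro-3-methylcyclobut-2-en-1-one | CC1=CC(=O)C1(Cl)Cl | intermediate
14 | 3-methylcyclobut-2-en-1-one | CC1=CC(=O)C1 | intermediate
15 | 3-methylbuta-1,3-dien-1-one, the vinylketene (not isolated) | C=C(C)C=C=O | intermediate
16 | racemic 3-[2-(benzyloxy)-4-methoxy-6-{[(triisopropylsilyl)oxy]methyl}phenoxy]-4-(prop-1-en-2-yl)cyclobut-2-en-1-one (not isolated) | C=C(C)C1C(=O)C=C1Oc2c(CO[Si](C(C)C)(C(C)C)C(C)C)cc(OC)cc2OCc3ccccc3 | intermediate
17 | (3E)-3-[2-(benzyloxy)-4-methoxy-6-{[(triisopropylsilyl)oxy]methyl}phenoxy]-5-methylhexa-1,3,5-trien-1-one, the dienylketene (not isolated) | O=C=C/C(Oc1c(CO[Si](C(C)C)(C(C)C)C(C)C)cc(OC)cc1OCc1ccccc1)=C\C(C)=C | intermediate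
18 | 3-[2-(benzyloxy)-4-methoxy-6-{[(triisopropylsilyl)oxy]methyl}phenoxy]-5-methylcyclohexa-2,4-dien-1-one (not isolated) | CC1=CC(Oc2c(CO[Si](C(C)C)(C(C)C)C(C)C)cc(OC)cc2OCc3ccccc3)=CC(=O)C1 | intermediate
19 | 3-[2-(benzyloxy)-4-methoxy-6-{[(triisopropylsilyl)oxy]methyl}phenoxy]-5-methylphenol | Cc1cc(O)cc(Oc2c(CO[Si](C(C)C)(C(C)C)C(C)C)cc(OC)cc2OCc3ccccc3)c1 | intermediate
20 | 3-[2-hydroxy-4-methoxy-6-{[(triisopropylsilyl)oxy]methyl}phenoxy]-5-methylphenol | Cc1cc(O)cc(Oc2c(O)cc(OC)cc2CO[Si](C(C)C)(C(C)C)C(C)C)c1 | intermediate
21 | 3-[2-hydroxy-6-(hydroxymethyl)-4-methoxyphenoxy]-5-methylphenol | Cc1cc(O)cc(Oc2c(O)cc(OC)cc2CO)c1 | intermediate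
22 | vinyl palmitate (ethenyl hexadecanoate) | CCCCCCCCCCCCCCCC(=O)OC=C | starting material
23 | betaethrin H, [3-hydroxy-2-(3-hydroxy-5-methylphenoxy)-5-methoxyphenyl]methyl hexadecanoate | CCCCCCCCCCCCCCCC(=O)OCc1cc(OC)cc(O)c1Oc1cc(C)cc(O)c1 | target

**Step count**

Total: 13 steps. Longest linear sequence: 11 steps (steps 1–7 and 10–13, from 1); the cyclobutenone branch (steps 8 and 9) joins at step 10.

**Steps most likely to fail**

1. Step 10. The aryl ynol ether is a weaker π-nucleophile than alkoxy- or silyloxyacetylenes, so its [2+2] capture of the vinylketene may be too slow; ketene dimerisation and thermal oligomerisation of the terminal alkyne would then take over. The fallback sets out from 11 and returns at 19. Commercial 3-methylbut-3-en-2-one would be trifluoroacetylated (LiN(SiMe3)2, CF3CO2CH2CF3, THF, −78 °C) to 1,1,1-trifluoro-5-methylhex-5-ene-2,4-dione F1. Diazo transfer with loss of the trifluoroacetyl group (MsN3, Et3N, H2O, MeCN) would then give 1-diazo-3-methylbut-3-en-2-one F2. Irradiation of F2 with 11 (300 nm, CH2Cl2, rt) should bring about a photochemical Wolff rearrangement to the same vinylketene 15 without heat, formed slowly in the presence of all of the ynol ether. Cycloaddition to 16, then continued irradiation or brief warming to 80 °C, should carry 16 through 17 and 18 to 19. This is the known photochemical, second-generation form of the benzannulation.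

2. Step 7. The terminal aryl ethynyl ether may be lost by acid-catalysed hydration to the aryl acetate or by oligomerisation during work-up and concentration, and the benzylic positions may be lithiated if the temperature drifts upward. The fallback sets out from phenol 7 and returns at 20, leaving out the alkynyl ether altogether. Commercial 3-bromo-5-methylphenol would be benzylated (BnBr, K2CO3, DMF) to 1-(benzyloxy)-3-bromo-5-methylbenzene F3. An Ullmann-type C–O coupling suited to hindered phenols (copper iodide CuI, picolinic acid, K3PO4, DMSO, 90 °C) would join F3 to 7, giving 1-(benzyloxy)-2-[3-(benzyloxy)-5-methylphenoxy]-5-methoxy-3-{[(triisopropylsilyl)oxy]methyl}benzene F4. Hydrogenolysis (H2, Pd/C, EtOAc) would remove both benzyl groups and give 20.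

3. Step 13. Acyl transfer to a benzylic alcohol crowded by the ortho aryloxy group may be slow or incomplete in the enzyme pocket, and non-enzymatic acylation of the phenols could creep in over long reaction times. The fallback sets out from 21 and returns at 23. All three hydroxyls would be acylated (palmitoyl chloride, Et3N, DMAP, CH2Cl2) to [3-(hexadecanoyloxy)-2-[3-(hexadecanoyloxy)-5-methylphenoxy]-5-methoxyphenyl]methyl hexadecanoate F5. The two aryl esters, far better acyl donors than the benzylic alkyl ester, would then be removed selectively by aminolysis with pyrrolidine (CH2Cl2, 0 °C), leaving 23.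

**Further compounds**

F1 | step 10 | 1,1,1-trifluoro-5-methylhex-5-ene-2,4-dione | C=C(C)C(=O)CC(=O)C(F)(F)F
F2 | step 10 | 1-diazo-3-methylbut-3-en-2-one | C=C(C)C(=O)C=[N+]=[N-]
F3 | step 7 | 1-(benzyloxy)-3-bromo-5-methylbenzene | Cc1cc(Br)cc(OCc2ccccc2)c1
F4 | step 7 | 1-(benzyloxy)-2-[3-(benzyloxy)-5-methylphenoxy]-5-methoxy-3-{[(triisopropylsilyl)oxy]methyl}benzene | Cc1cc(OCc2ccccc2)cc(Oc3c(CO[Si](C(C)C)(C(C)C)C(C)C)cc(OC)cc3OCc4ccccc4)c1
F5 | step 13 | [3-(hexadecanoyloxy)-2-[3-(hexadecanoyloxy)-5-methylphenoxy]-5-methoxyphenyl]methyl hexadecanoate | CCCCCCCCCCCCCCCC(=O)OCc1cc(OC)cc(OC(=O)CCCCCCCCCCCCCCC)c1Oc1cc(C)cc(OC(=O)CCCCCCCCCCCCCCC)c1
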